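The readings were computed for substances that don't exist, noise included.

Will the J in this flask be used up by 3.0 h, or will Q give out first? The meeting had this before it:

| setting | gamma | alpha | delta | flask |
|---|---|---|---|---|
| J | 0.34 M | 0.75 M | 0.50 M | 0.50 M |
| Q | 1.25 M | 1.25 M | 1.25 M | 1.25 M |
| X | 0.50 M | 0.50 M | 1 M | 0.500 M |
| G | 5 mM | 5 mM | 5 mM | 5.0 mM |
| remark | run made earlier | run made earlier | run made earlier |  |
| time |  |  |  | 3.0 h |

| run | time / h | J / % | L / % |
|---|---|---|---|
| gamma | 0.417 | 1 | 97 |
| gamma | 0.833 | 2 | 99 |
| gamma | 1.33 | 2 | 99 |
| gamma | 1.50 | 0 | 102 |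
| gamma | 2.00 | 0 | 99 |
| gamma | 2.50 | 0 | 102 |
| alpha | 0.200 | 22 | 80 |
| alpha | 0.333 | 15 | 87 |
| alpha | 0.500 | 14 | 87 |
| alpha | 0.833 | 5 | 92 |
| alpha | 1.33 | 3 | 96 |
| alpha | 2.50 | 3 | 96 |
| delta | 0.200 | 42 | 58 |
| delta | 0.333 | 34 | 62 |
| delta | 0.667 | 34 | 64 |
| delta | 1.33 | 35 | 67 |
| delta | 2.50 | 35 | 65 |

(standard deviation of a reading: 2 percentage points)

- the reaction counts as stopped when no species that holds the J changes by six tenths of a point or more over the second half of the time

- which holds at 3.0 h: what has brought the reaction to rest, or that it has not come to rest (all of J has reacted / no working catalyst is left / Q has run out first / it is still moving)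
- how much of the J has reacted by 3.0 h
- how much L there is at 3.0 h, in percent of the J charged

The first speaker went to the blackboard and proposed to leave the large amounts aside and reckon one small difference: if J and X each take one Q, the flask's charge of Q stands 0.250 M above their joint demand. She called this the Q margin, start [Q] less start [J] less start [X]. She pointed out that the runs fall in order of it. The gamma run, at 0.410 M, ended with J at 0 %; the alpha run, at 0 M, ended at a reading of 3 %; and the delta run, at −0.250 M, stood still at 35 %.

A second member objected that X might be killing G rather than using Q. The first speaker replied that the alpha run, with the flask's [X] and [G], had used 0.728 M of J, more than the flask's charge of 0.50 M. She added that the gamma run read J at 0 % by 1.50 h, earlier than the flask's 3.0 h. Her reckoning for the flask was therefore J used up, L close to the J charged, and 20.0 % of the Q charge left over.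

The forecast gave all of J has reacted, 99.5 % reacted and L at 99 %, in its words “I expect J to be essentially consumed”.

The flask gives all of J has reacted, with >99.9 % of J reacted and L at >99.9 %.

    J + Q + G → G + L (k = 2.50 /M²/s)
    X + Q + G → G + E (k = 5.50 /M²/s)
    2 G ⇌ D, settled at all times (K = 360 /M)

In the flask, Q stands at 20 % of its charge after 3.00 h, which is 0.250 M, the margin. The neighbour flask has [X] raised to 1.2 M, so its margin is −0.450 M, a shortfall. In the neighbour flask, Q, the limiting reagent, stands at 0 %, while J stays at 46 % and X at 18 % of their charges. Together those two leftovers come to 0.446 M, about the size of the shortfall. L in the neighbour flask stands at 53.8 % of the J charged.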